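(The data were computed on assumed constants, noise included.)

At 15 °C the alder run levels off by about 4.00 d, and at 26 °C the maple run has levelled off at its first reading, 1.25 d. So 12 d at 20 °C gives dawn and autumn time to arrive.

all flasks: E 0.108 M

|  | G | temperature | remark | time |
|---|---|---|---|---|
| alder | 0.47 M | 15 °C | run made earlier |  |
| maple | 1.6 M | 26 °C | run made earlier |  |
| dawn | 0.54 M | 20 °C |  | 12 d |
| autumn | 2.0 M | 20 °C |  | 12 d |

| run | time / d | Q / % | G / % |
|---|---|---|---|
| alder | 0.625 | 10.9 | 67.3 |
| alder | 1.04 | 14.7 | 63.2 |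
| alder | 1.67 | 16.9 | 59.6 |
| alder | 2.50 | 19.8 | 56.4 |
| alder | 4.00 | 21.7 | 55.4 |
| alder | 6.00 | 22.7 | 54.3 |
| alder | 8.00 | 22.3 | 53.6 |
| maple | 1.25 | 47.4 | 45.3 |
| maple | 2.50 | 46.9 | 43.2 |
| maple | 4.00 | 46.1 | 44.5 |
| maple | 5.00 | 45.2 | 43.5 |
| maple | 6.00 | 45.0 | 43.2 |
| maple | 8.00 | 43.8 | 42.3 |

(standard deviation of a reading: 0.5 percentage points)

- percentages count the G that a species holds: one Q counts as two
- the analysis behind the earlier runs scatters by 0.5 percentage points, standard deviation

* which one finishes higher in amount of Q, in percent of the G charged ("neither" within 2 percentage points) (dawn / autumn / neither)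
* amount of Q at the end, in percent of the G charged, dawn
* amount of Q at the end, in percent of the G charged, autumn

Q and G together fall short of the charge by 0.108 M in alder and 0.117 M in maple, close to the 0.108 M of E. So E, the limiting reagent, appears to take its own amount of G, and the G open to Q is the charge of G less the charge of E. Amount of Q over the square of amount of G reads 0.819 L mol⁻¹ in alder and 0.722 L mol⁻¹ in maple. Their mean, 0.770 L mol⁻¹, is the holding ratio.

The G open to Q, shared out between G and Q by this ratio, each Q taking two G, gives this reckoning's ceiling: 25.1% for dawn and 53.1% for autumn. Q and G also drain slowly. Over 12 d, charged wholly to Q, the pace of maple would take 12 percentage points, and that of alder 3.6 points. Since 20 °C lies between their temperatures, the mean of the two paces, 7.7 points, stands in for the loss in dawn and in autumn; the two runs differ in their charge of G as well, so this is an estimate. The estimated floors are then 17.4% for dawn and 45.4% for autumn, so the floor of autumn stands above the ceiling of dawn.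

The forecast says autumn, with 23% (20.5% to 25.5%) for dawn and 48% (43% to 53%) for autumn, on the ground that “E binds G 1:1, removing about 0.108 M”. Both central values stand inside the bracket.

The simulation gives autumn, with 24.3% for dawn and 49.8% for autumn.

    2 G ⇌ Q (K = 0.790 L mol⁻¹, k = 0.0240 L mol⁻¹ h⁻¹, Ea = 72.0 kJ mol⁻¹, ΔH = −8.00 kJ mol⁻¹)
    G + E → L (k = 1.00 L mol⁻¹ h⁻¹, Ea = 75.0 kJ mol⁻¹)
    2 G → J (k = 2.60 × 10⁻⁴ L mol⁻¹ h⁻¹, Ea = 92.0 kJ mol⁻¹)
    (constants at 20 °C)

Dawn ends 0.8 points under its ceiling, with J at 2.49%, and autumn ends 3.3 points under its ceiling, with J at 5.29%. The neighbour of dawn charged with 0.27 M of E has 0.270 M of G open to Q, and the same holding ratio gives it a ceiling of 12.0%. That neighbour ends with Q at 11.8% and L at 50.0%.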